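The route rests on cutting the aryl ether bond O1–C8a of ring C, so that the C2–O bond, and with it the C2 stereocentre, is never touched after it is set. The key step is a copper-catalysed intramolecular O-arylation of an unprotected, open-chain 1,3-diol that carries a bromine at C8a of ring A. It closes ring C in one operation, selects the C2 hydroxyl by ring size alone and conserves all stereocentres. It exploits C8a being ortho to the C4 side chain and meta to O5 and O7. C4 is held at the carbinol level to shut off retro-aldol cleavage and dehydration. Later oxidation restores the ketone and lets acidic C3–H settle trans.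

Key step: step 6

Remark: flavanone numbering (O1, C2, C3, C4, C4a, C5 to C8, C8a) is used for the same atoms in the open-chain precursors.
Assumption: the four benzyl ether starting materials are taken as catalogue compounds; each is otherwise one O-benzylation away from phloroacetophenone, 3-bromo-4-hydroxybenzaldehyde, 4-hydroxyacetophenone or 5-bromoresorcinol.
Assumption: the facial sense of (−)-Ipc2BOTf is taken from the chair model that holds for Ipc2B reagents made from (+)-α-pinene (Si face of the aldehyde); should the opposite sense be found, the antipodal reagent is used and nothing else changes.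

Step 1
Reactants: 1 1-[2,4-bis(benzyloxy)-6-hydroxyphenyl]ethan-1-one; 2 4-(benzyloxy)-3-bromobenzaldehyde
Product: 3 (E)-1-[2,4-bis(benzyloxy)-6-hydroxyphenyl]-3-[4-(benzyloxy)-3-bromophenyl]prop-2-en-1-one
Conditions: KOH, EtOH–THF, rt
Reagents that add atoms: none
Why: Claisen–Schmidt condensation, in which the methyl ketone enolate adds to the non-enolisable aldehyde and E1cB loss of water gives the conjugated E-enone, while the hydrogen-bonded ortho phenol stays free for the next ring closure.

Step 2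
Reactants: 3 (E)-2'-hydroxychalcone
Product: 4 5,7-bis(benzyloxy)-2-[4-(benzyloxy)-3-bromophenyl]-4H-chromen-4-one
Conditions: I2 (catalytic), DMSO, 120 °C
Reagents that add atoms: none
Why: Iodine-catalysed oxidative cyclisation of a 2'-hydroxychalcone to a flavone, in which the phenol closes on the enone and the new ring is dehydrogenated through iodine while DMSO re-oxidises HI, conditions that aryl bromides and benzyl ethers tolerate.

Step 3
Reactants: 4 3'-bromoflavone; 5 1-[4-(benzyloxy)phenyl]ethan-1-one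
Product: 6 5,7-bis(benzyloxy)-2-(4-(benzyloxy)-3-{2-[4-(benzyloxy)phenyl]-2-oxoethyl}phenyl)-4H-chromen-4-one
Conditions: Pd2(dba)3, 2-dicyclohexylphosphino-2'-methylbiphenyl, K3PO4, toluene, 90 °C
Reagents that add atoms: none
Why: Palladium-catalysed ketone α-arylation, in which zerovalent palladium inserts into the only C–Br bond, the enolate of 5 binds and reductive elimination forms the future C3–aryl bond, while the ortho benzyloxy group and the acidity of the product stop a second arylation and the mild phosphate base spares the chromone.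

Step 4
Reactants: 7 1,3-bis(benzyloxy)-5-bromobenzene
Product: 9 2,4-bis(benzyloxy)-6-bromobenzaldehyde, via iminium chloride 8 (not isolated)
Conditions: POCl3, DMF, 0 to 80 °C; then ice-water
Reagents that add atoms: N,N-dimethylformamide, CN(C)C=O; water, O
Why: Vilsmeier–Haack formylation, in which the chloroiminium ion attacks the position para to one benzyloxy group and ortho to the other, next to bromine, in preference to the more crowded site between the two benzyloxy groups, and water then hydrolyses iminium salt 8.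

Step 5
Reactants: 6 aryl benzyl ketone; 9 2,4-bis(benzyloxy)-6-bromobenzaldehyde
Product: 12 (1S,2R,3R)-1-[2,4-bis(benzyloxy)-6-bromophenyl]-3-[4-(benzyloxy)phenyl]-2-{2-(benzyloxy)-5-[5,7-bis(benzyloxy)-4-oxo-4H-chromen-2-yl]phenyl}propane-1,3-diol (all-syn; C4 S and C3 R and C2 R in flavanone numbering), via Z-boron enolate 10 (not isolated), via boron aldolate 11 (not isolated)
Conditions: (−)-Ipc2BOTf (excess), iPr2NEt, CH2Cl2, −78 °C; 9, −78 to −20 °C; LiBH4, −78 °C; then H2O2, MeOH, pH 7 buffer, 0 °C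
Reagents that add atoms: none
Why: Chiral boron-mediated aldol reaction followed by in situ chelate-controlled reduction of Narasaka–Prasad type, in which Z-enolate 10 reacts through a Zimmerman–Traxler chair whose isopinocampheyl ligands expose the Si face of 9 and so set C4 (S) with C3 syn to it, and external hydride then attacks the six-membered boron chelate 11 to give the 1,3-syn diol, which relays the C4 configuration to C2 (R).

Step 6
Reactants: 12 all-syn bromo diol
Product: 13 (2R,3S,4S)-5,7-bis(benzyloxy)-2-[4-(benzyloxy)phenyl]-3-{2-(benzyloxy)-5-[5,7-bis(benzyloxy)-4-oxo-4H-chromen-2-yl]phenyl}chroman-4-ol (2,3-cis-3,4-trans)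
Conditions: CuI (10 mol %), 3,4,7,8-tetramethyl-1,10-phenanthroline (20 mol %), Cs2CO3, toluene, 100 °C, argon
Reagents that add atoms: none
Why: Carbonate converts the C2 hydroxyl into an alkoxide bound to monovalent copper, the C8a–Br bond adds oxidatively to give an aryl alkoxide complex of trivalent copper, and reductive elimination forms O1–C8a. The closest known reaction type is the intramolecular Ullmann-type etherification that turns 3-(2-halophenyl)propan-1-ols into chromans. Ring C closes in a six-membered mode, 6-exo with respect to the departing C–Br bond, by way of a seven-membered cupracycle. No stereocentre is created: the C2–O bond is never broken, so C2 stays R, and C3 and C4 are spectators because, with C4 at the carbinol level, C3–H is not acidic and no carbonyl group is present to accept a retro-aldol cleavage or to drive loss of water. The selectivity needed is C2–OH over C4–OH, and ring size secures it, since the C4 oxygen could only give a four-membered benzoxete and can at most hold copper next to the bromide. C8a lies meta to the C5 and C7 benzyloxy groups, so their donation does not reach the reacting carbon, and it carries the only carbon–halogen bond of the molecule.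

Step 7
Reactants: 13 2,3-cis-3,4-trans flavan-4-ol
Product: 15 (2R,3S)-5,7-bis(benzyloxy)-2-[4-(benzyloxy)phenyl]-3-{2-(benzyloxy)-5-[5,7-bis(benzyloxy)-4-oxo-4H-chromen-2-yl]phenyl}chroman-4-one (2,3-trans), via cis ketone 14 (not isolated)
Conditions: Dess–Martin periodinane, CH2Cl2, 0 °C to rt; then Et3N (excess), rt
Reagents that add atoms: none
Why: Dess–Martin oxidation of the only free hydroxyl gives cis ketone 14, whose C3–H, now flanked by the carbonyl group and an aryl ring, is exchanged by the weak amine base so that C3 equilibrates to the diequatorial 2,3-trans isomer (thermodynamic epimerisation), while C2, which bears no acidic hydrogen, is untouched.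

Step 8
Reactants: 15 hexa-O-benzyl ether of the target
Product: 16 (2R,3S)-3-[5-(5,7-dihydroxy-4-oxo-4H-chromen-2-yl)-2-hydroxyphenyl]-5,7-dihydroxy-2-(4-hydroxyphenyl)chroman-4-one (CNP0324936.1)
Conditions: H2 (1 atm), Pd/C, EtOAc–MeOH, rt
Reagents that add atoms: none
Why: Heterogeneous hydrogenolysis of the six benzyl ethers under neutral conditions, which neither enolise C3 nor open ring C, so that both stereocentres survive, and which at ambient pressure should leave the chromone double bond alone.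

Compound list
1 | 1-[2,4-bis(benzyloxy)-6-hydroxyphenyl]ethan-1-one | CC(=O)c1c(O)cc(OCc2ccccc2)cc1OCc1ccccc1 | starting material
2 | 4-(benzyloxy)-3-bromobenzaldehyde | O=Cc1ccc(OCc2ccccc2)c(Br)c1 | starting material
3 | (E)-1-[2,4-bis(benzyloxy)-6-hydroxyphenyl]-3-[4-(benzyloxy)-3-bromophenyl]prop-2-en-1-one | O=C(/C=C/c1ccc(OCc2ccccc2)c(Br)c1)c1c(O)cc(OCc2ccccc2)cc1OCc1ccccc1 | intermediate
4 | 5,7-bis(benzyloxy)-2-[4-(benzyloxy)-3-bromophenyl]-4H-chromen-4-one | O=c1cc(-c2ccc(OCc3ccccc3)c(Br)c2)oc2cc(OCc3ccccc3)cc(OCc3ccccc3)c12 | intermediate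
5 | 1-[4-(benzyloxy)phenyl]ethan-1-one | CC(=O)c1ccc(OCc2ccccc2)cc1 | starting material
6 | 5,7-bis(benzyloxy)-2-(4-(benzyloxy)-3-{2-[4-(benzyloxy)phenyl]-2-oxoethyl}phenyl)-4H-chromen-4-one | O=C(Cc1cc(-c2cc(=O)c3c(OCc4ccccc4)cc(OCc4ccccc4)cc3o2)ccc1OCc1ccccc1)c1ccc(OCc2ccccc2)cc1 | intermediate
7 | 1,3-bis(benzyloxy)-5-bromobenzene | Brc1cc(OCc2ccccc2)cc(OCc2ccccc2)c1 | starting material
8 | N-{[2,4-bis(benzyloxy)-6-bromophenyl]methylidene}-N-methylmethanaminium chloride | C[N+](C)=Cc1c(Br)cc(OCc2ccccc2)cc1OCc1ccccc1.[Cl-] | intermediate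
9 | 2,4-bis(benzyloxy)-6-bromobenzaldehyde | O=Cc1c(Br)cc(OCc2ccccc2)cc1OCc1ccccc1 | intermediate
10 | (Z)-bis(isopinocampheyl)boron enolate of 6 (O–B and the flavone-bearing aryl group cis on the double bond) | C[C@@H]1[C@H]2C[C@H](C2(C)C)C[C@H]1B([C@@H]1C[C@@H]2C[C@H]([C@H]1C)C2(C)C)O/C(c1ccc(OCc2ccccc2)cc1)=C\c1cc(-c2cc(=O)c3c(OCc4ccccc4)cc(OCc4ccccc4)cc3o2)ccc1OCc1ccccc1 | intermediate
11 | bis(isopinocampheyl)boron aldolate, 3,4-syn, C4 (S), ketone at C2 | C[C@@H]1[C@H]2C[C@H](C2(C)C)C[C@H]1B([C@@H]1C[C@@H]2C[C@H]([C@H]1C)C2(C)C)O[C@H](c1c(Br)cc(OCc2ccccc2)cc1OCc1ccccc1)[C@H](c1cc(-c2cc(=O)c3c(OCc4ccccc4)cc(OCc4ccccc4)cc3o2)ccc1OCc1ccccc1)C(=O)c1ccc(OCc2ccccc2)cc1 | intermediate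
12 | (1S,2R,3R)-1-[2,4-bis(benzyloxy)-6-bromophenyl]-3-[4-(benzyloxy)phenyl]-2-{2-(benzyloxy)-5-[5,7-bis(benzyloxy)-4-oxo-4H-chromen-2-yl]phenyl}propane-1,3-diol (all-syn) | O[C@H](c1c(Br)cc(OCc2ccccc2)cc1OCc1ccccc1)[C@H](c1cc(-c2cc(=O)c3c(OCc4ccccc4)cc(OCc4ccccc4)cc3o2)ccc1OCc1ccccc1)[C@@H](O)c1ccc(OCc2ccccc2)cc1 | intermediate
13 | (2R,3S,4S)-hexa-O-benzyl flavan-4-ol, 2,3-cis-3,4-trans | O[C@@H]1c2c(OCc3ccccc3)cc(OCc3ccccc3)cc2O[C@@H](c2ccc(OCc3ccccc3)cc2)[C@H]1c1cc(-c2cc(=O)c3c(OCc4ccccc4)cc(OCc4ccccc4)cc3o2)ccc1OCc1ccccc1 | intermediate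
14 | (2R,3R)-hexa-O-benzyl chroman-4-one, 2,3-cis | O=C1c2c(OCc3ccccc3)cc(OCc3ccccc3)cc2O[C@@H](c2ccc(OCc3ccccc3)cc2)[C@H]1c1cc(-c2cc(=O)c3c(OCc4ccccc4)cc(OCc4ccccc4)cc3o2)ccc1OCc1ccccc1 | intermediate
15 | (2R,3S)-hexa-O-benzyl chroman-4-one, 2,3-trans | O=C1c2c(OCc3ccccc3)cc(OCc3ccccc3)cc2O[C@@H](c2ccc(OCc3ccccc3)cc2)[C@@H]1c1cc(-c2cc(=O)c3c(OCc4ccccc4)cc(OCc4ccccc4)cc3o2)ccc1OCc1ccccc1 | intermediate
16 | (2R,3S)-3-[5-(5,7-dihydroxy-4-oxo-4H-chromen-2-yl)-2-hydroxyphenyl]-5,7-dihydroxy-2-(4-hydroxyphenyl)chroman-4-one | O=C1c2c(O)cc(O)cc2O[C@@H](c2ccc(O)cc2)[C@@H]1c1cc(-c2cc(=O)c3c(O)cc(O)cc3o2)ccc1O | target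

Total step count: 8
Longest linear sequence: 7 steps (1, 2, 3, 5, 6, 7, 8)

Steps most likely to fail

Step 6 (key step). Two processes may go wrong. Hydride may transfer from the free C4 carbinol to the metallated C8a position, with reductive loss of bromine. The 1,3-diolate may also bind copper so firmly that turnover stops. The fallback sets out from 6 and 9 and comes back at 15.
- The aldol reaction of step 5 is run with the antipodal reagent (+)-Ipc2BOTf and worked up with H2O2 at pH 7 without borohydride, which should give the enantiomeric syn aldol ketone F1.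
- An Evans–Tishchenko reaction (PhCHO, catalytic SmI2, THF, −10 °C) delivers hydride inside the samarium hemiacetal chelate. This sets C2 (R) 1,3-anti to C4 and at the same time caps the C4 oxygen, giving the C4 benzoate bearing a free C2 hydroxyl F2.
- With no C4 alkoxide left, the same O1–C8a bond is closed by palladium-catalysed intramolecular C–O coupling (Pd(OAc)2, 2-(di-tert-butylphosphino)-1,1'-binaphthyl, Cs2CO3, toluene, 70 °C) to the 2,3-trans flavan-4-yl benzoate F3.
- K2CO3 in MeOH–THF frees the 2,3-trans-3,4-trans flavan-4-ol F4, and Dess–Martin oxidation should give 15 directly, with C3 already trans.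

Step 5. Facial selectivity towards the doubly ortho-substituted aldehyde may be poor. The chromone carbonyl may also capture part of the boron triflate, which slows enolisation. The fallback sets out from 6 and 9 and comes back at 13; it moves absolute control from a chiral reagent to a classical resolution.
- The same aldol–reduction sequence run with achiral Bu2BOTf should give 12 together with its mirror image, the ent-diol F5.
- The conditions of step 6 turn this racemate into 13 and the ent-flavan-4-ol F6.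
- The single free hydroxyl at C4 is esterified with (S)-O-methylmandelic acid (EDC, DMAP, CH2Cl2) to the mandelate of 13 F7 and the mandelate of the enantiomer F8. These are diastereomers and are separated by chromatography or crystallisation.
- K2CO3 in MeOH cleaves F7 back to 13.

Step 8. The chromone C2=C3 bond may be saturated, or the benzylic C2–O1 bond of ring C may be hydrogenolysed, before the last benzyl ether has gone. The fallback sets out from 15 and comes back at 16. The reductive cleavage is replaced by Lewis acid dealkylation with a cation trap (BCl3, pentamethylbenzene, CH2Cl2, −78 °C). This removes the benzyl groups as cations and touches neither the alkene nor the C2–O1 bond. No new compound arises on the way (F0).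

Further compounds
F1 | step 6 | enantiomeric syn aldol ketone, C3 (R) and C4 (R) in flavanone numbering, ketone at C2 | O[C@@H](c1c(Br)cc(OCc2ccccc2)cc1OCc1ccccc1)[C@@H](c1cc(-c2cc(=O)c3c(OCc4ccccc4)cc(OCc4ccccc4)cc3o2)ccc1OCc1ccccc1)C(=O)c1ccc(OCc2ccccc2)cc1
F2 | step 6 | C4 benzoate bearing a free C2 hydroxyl, 3,4-syn and 2,4-anti, C2 (R) | O=C(O[C@@H](c1c(Br)cc(OCc2ccccc2)cc1OCc1ccccc1)[C@@H](c1cc(-c2cc(=O)c3c(OCc4ccccc4)cc(OCc4ccccc4)cc3o2)ccc1OCc1ccccc1)[C@@H](O)c1ccc(OCc2ccccc2)cc1)c1ccccc1
F3 | step 6 | 2,3-trans-3,4-trans flavan-4-yl benzoate | O=C(O[C@H]1c2c(OCc3ccccc3)cc(OCc3ccccc3)cc2O[C@@H](c2ccc(OCc3ccccc3)cc2)[C@@H]1c1cc(-c2cc(=O)c3c(OCc4ccccc4)cc(OCc4ccccc4)cc3o2)ccc1OCc1ccccc1)c1ccccc1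
F4 | step 6 | (2R,3R,4R)-hexa-O-benzyl flavan-4-ol, 2,3-trans-3,4-trans | O[C@H]1c2c(OCc3ccccc3)cc(OCc3ccccc3)cc2O[C@@H](c2ccc(OCc3ccccc3)cc2)[C@@H]1c1cc(-c2cc(=O)c3c(OCc4ccccc4)cc(OCc4ccccc4)cc3o2)ccc1OCc1ccccc1
F5 | step 5 | ent-diol, (1R,2S,3S), mirror image of 12 | O[C@@H](c1c(Br)cc(OCc2ccccc2)cc1OCc1ccccc1)[C@@H](c1cc(-c2cc(=O)c3c(OCc4ccccc4)cc(OCc4ccccc4)cc3o2)ccc1OCc1ccccc1)[C@H](O)c1ccc(OCc2ccccc2)cc1
F6 | step 5 | ent-flavan-4-ol, (2S,3R,4R), mirror image of 13 | O[C@H]1c2c(OCc3ccccc3)cc(OCc3ccccc3)cc2O[C@H](c2ccc(OCc3ccccc3)cc2)[C@@H]1c1cc(-c2cc(=O)c3c(OCc4ccccc4)cc(OCc4ccccc4)cc3o2)ccc1OCc1ccccc1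
F7 | step 5 | (S)-O-methylmandelate of 13 | CO[C@@H](c1ccccc1)C(=O)O[C@@H]1c2c(OCc3ccccc3)cc(OCc3ccccc3)cc2O[C@@H](c2ccc(OCc3ccccc3)cc2)[C@H]1c1cc(-c2cc(=O)c3c(OCc4ccccc4)cc(OCc4ccccc4)cc3o2)ccc1OCc1ccccc1
F8 | step 5 | (S)-O-methylmandelate of the enantiomer F6 | CO[C@@H](c1ccccc1)C(=O)O[C@H]1c2c(OCc3ccccc3)cc(OCc3ccccc3)cc2O[C@H](c2ccc(OCc3ccccc3)cc2)[C@@H]1c1cc(-c2cc(=O)c3c(OCc4ccccc4)cc(OCc4ccccc4)cc3o2)ccc1OCc1ccccc1
F0 | step 8 | none | none
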